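**Plan**
1. Last cut first: the three butanoyl groups are carried as cyclopropyl ketones and the three phenols as benzyl ethers, all released in one hydrogenolysis.
2. Both outer rings are then cut together: in each, the two ring C–C bonds that tie the C(OH)–CMe2–C(OH) segment to the carbon bearing the bridge CH2 and to the carbon bearing the acyl group. This leaves 2,2-dimethylmalonyl dichloride (twice) and a central arene with two 1,3-diketone arms.
3. The arms are cut at their CH2–CH2 bonds (diketone dianion plus benzylic chloride), then at the two ArCH2 carbons (chloromethylation) and at the aryl–acyl bond (Vilsmeier–Haack acylation of 1,3,5-tris(benzyloxy)benzene).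
4. Forward order: central ring acylated, two CH2Cl groups, two diketone arms, then outer rings A and B closed at once with four new C–C bonds, then global hydrogenolysis.
5. Enabling feature: each outer ring is a 2-acyl-4,4-dimethylcyclohexane-1,3,5-trione. Ring atoms C3–C4–C5 are a dimethylmalonyl unit; C6–C1–C2 with the exocyclic acyl carbon are a 1,3-diketone, nucleophilic at C6 and C2. The mirror plane through the central ring makes rings A and B equal.
6. Stereochemistry: the target has no stereocenter, so nothing has to be controlled.

Key step: step 4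

Remark: the target is taken as the enol tautomer drawn; the tautomers of the trione rings are one compound.

**Step 1**
Reactants: 1 1,3,5-tris(benzyloxy)benzene; 2 N,N-dimethylcyclopropanecarboxamide
Product: 4 cyclopropyl[2,4,6-tris(benzyloxy)phenyl]methanone, via aryl iminium chloride 3 (not isolated)
Conditions: POCl3 (1.5 equiv), ClCH2CH2Cl, 70 °C; then H2O, 60 °C
Reagents that add atoms: water, O
Why: Vilsmeier–Haack acylation, in which the chloroiminium ion from 2 and POCl3 should substitute the triply activated ring once (iminium 3 is deactivated) without the strong Lewis acid that would cleave benzyl ethers, and hydrolysis of 3 gives the ketone.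

**Step 2**
Reactants: 4 cyclopropyl[2,4,6-tris(benzyloxy)phenyl]methanone; 5 chloromethyl methyl ether
Product: 6 [2,4,6-tris(benzyloxy)-3,5-bis(chloromethyl)phenyl](cyclopropyl)methanone
Conditions: 5 (10 equiv), ZnCl2 (0.2 equiv), CH2Cl2, 0 °C to rt; used crude
Reagents that add atoms: none
Why: Blanc-type chloromethylation (electrophilic aromatic substitution), in which both remaining ring positions are ortho or para to three benzyloxy groups, the flanked and twisted ketone deactivates little, and the large excess of 5 should favour chloromethylation over diarylmethane formation.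

**Step 3**
Reactants: 6 [2,4,6-tris(benzyloxy)-3,5-bis(chloromethyl)phenyl](cyclopropyl)methanone; 7 1-cyclopropylbutane-1,3-dione
Product: 9 5,5'-[2,4,6-tris(benzyloxy)-5-(cyclopropanecarbonyl)-1,3-phenylene]bis(1-cyclopropylpentane-1,3-dione), via dilithium dienediolate 8 (not isolated)
Conditions: 7 (2.4 equiv), LiN(iPr)2 (4.8 equiv), THF, 0 °C; then 6, −78 to 0 °C; aq. NH4Cl
Reagents that add atoms: none
Why: γ-alkylation of a β-diketone dianion, in which the second deprotonation of 7 can occur only at the methyl group (the cyclopropyl methine would give an alkylidenecyclopropane enolate and is not deprotonated), so the terminal carbanion of 8 should displace each reactive benzylic chloride, while the aryl cyclopropyl ketone has no enolizable hydrogen.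

**Step 4**
Reactants: 9 5,5'-[2,4,6-tris(benzyloxy)-5-(cyclopropanecarbonyl)-1,3-phenylene]bis(1-cyclopropylpentane-1,3-dione); 10 2,2-dimethylmalonyl dichloride
Product: 12 6,6'-{[2,4,6-tris(benzyloxy)-5-(cyclopropanecarbonyl)-1,3-phenylene]bis(methylene)}bis[2-(cyclopropanecarbonyl)-3,5-dihydroxy-4,4-dimethylcyclohexa-2,5-dien-1-one], via tetralithium bis(dienediolate) 11 (not isolated)
Conditions: LiN(iPr)2 (4.2 equiv), THF, −78 to 0 °C; LiN(SiMe3)2 (4.4 equiv); 10 (2.2 equiv), −78 °C to rt; then NaOMe (0.3 equiv), MeOH, rt; aq. HCl
Reagents that add atoms: none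
Why: Proposed new method: each arm is deprotonated twice to a 1,3-diketone dianion whose terminal carbanion (the CH2 next to the bridge methylene) attacks one COCl of 10 to form C5–C6, and the central carbon of the resulting 1,3,5-triketone enolate then closes onto the second COCl to form C2–C3, so that each outer ring gains both bonds to the C(=O)–CMe2–C(=O) unit in one flask; the closest known reaction types are the terminal acylation of β-diketone dianions, the Claisen cyclization of 3,5,7-triketo esters to acylphloroglucinols and the Effenberger cyclization of ketone enol derivatives with malonyl dichloride. Each of the two six-membered rings closes in the 6-exo-trig mode by attack of an enolate carbon on an acyl chloride carbonyl. No stereocenter is formed. The step needs site selectivity among the α-carbons, C- over O-acylation in the ring closure and ring closure over bridging of the two arms: the first is secured by the cyclopropyl groups and the non-enolizable aryl ketone, the third by the six-membered transition state and the neopentyl-type hindrance of 10, and the second by the methoxide stage, which should open any enol lactone to the methyl ester and let it close again at carbon to the trione, the only isomer held as a doubly stabilized enolate. LiN(SiMe3)2 is present so that the acidic product does not protonate carbanion that has not yet reacted.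

**Step 5**
Reactants: 12 the tris(benzyl ether) tris(cyclopropyl ketone) from step 4
Product: 13 6,6'-[(5-butanoyl-2,4,6-trihydroxy-1,3-phenylene)bis(methylene)]bis(2-butanoyl-3,5-dihydroxy-4,4-dimethylcyclohexa-2,5-dien-1-one)
Conditions: H2 (4 bar), 10% Pd/C, EtOAc–AcOH, rt to 40 °C
Reagents that add atoms: none
Why: catalytic hydrogenolysis, which should cleave the three aryl benzyl ethers and open each conjugated cyclopropyl ketone at the C–C bond next to the carbonyl (the bond that overlaps with the carbonyl π system) to the n-propyl ketone, so that the three butanoyl groups and the three phenols are released together.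

**Compound list**
1 | 1,3,5-tris(benzyloxy)benzene | c1c(OCc2ccccc2)cc(OCc2ccccc2)cc1OCc1ccccc1 | starting material
2 | N,N-dimethylcyclopropanecarboxamide | CN(C)C(=O)C1CC1 | starting material
3 | N-{cyclopropyl[2,4,6-tris(benzyloxy)phenyl]methylidene}-N-methylmethanaminium chloride | C[N+](C)=C(C1CC1)c1c(OCc2ccccc2)cc(OCc2ccccc2)cc1OCc1ccccc1.[Cl-] | intermediate
4 | cyclopropyl[2,4,6-tris(benzyloxy)phenyl]methanone | O=C(C1CC1)c1c(OCc2ccccc2)cc(OCc2ccccc2)cc1OCc1ccccc1 | intermediate
5 | chloromethyl methyl ether | COCCl | starting material
6 | [2,4,6-tris(benzyloxy)-3,5-bis(chloromethyl)phenyl](cyclopropyl)methanone | O=C(C1CC1)c1c(OCc2ccccc2)c(CCl)c(OCc2ccccc2)c(CCl)c1OCc1ccccc1 | intermediate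
7 | 1-cyclopropylbutane-1,3-dione | CC(=O)CC(=O)C1CC1 | starting material
8 | dilithium 1-cyclopropylbuta-1,3-diene-1,3-bis(olate) | [Li+].[Li+].C=C([O-])C=C([O-])C1CC1 | intermediate
9 | 5,5'-[2,4,6-tris(benzyloxy)-5-(cyclopropanecarbonyl)-1,3-phenylene]bis(1-cyclopropylpentane-1,3-dione) | O=C(C1CC1)c1c(OCc2ccccc2)c(CCC(=O)CC(=O)C2CC2)c(OCc2ccccc2)c(CCC(=O)CC(=O)C2CC2)c1OCc1ccccc1 | intermediate
10 | 2,2-dimethylmalonyl dichloride | CC(C)(C(=O)Cl)C(=O)Cl | starting material
11 | tetralithium salt of 9 deprotonated twice in each diketone arm | [Li+].[Li+].[Li+].[Li+].O=C(C1CC1)c1c(OCc2ccccc2)c(CC=C([O-])C=C([O-])C2CC2)c(OCc2ccccc2)c(CC=C([O-])C=C([O-])C2CC2)c1OCc1ccccc1 | intermediate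
12 | 6,6'-{[2,4,6-tris(benzyloxy)-5-(cyclopropanecarbonyl)-1,3-phenylene]bis(methylene)}bis[2-(cyclopropanecarbonyl)-3,5-dihydroxy-4,4-dimethylcyclohexa-2,5-dien-1-one] | O=C(C1CC1)C1=C(O)C(C)(C)C(O)=C(Cc2c(OCc3ccccc3)c(CC3=C(O)C(C)(C)C(O)=C(C(=O)C4CC4)C3=O)c(OCc3ccccc3)c(C(=O)C3CC3)c2OCc2ccccc2)C1=O | intermediate
13 | 6,6'-[(5-butanoyl-2,4,6-trihydroxy-1,3-phenylene)bis(methylene)]bis(2-butanoyl-3,5-dihydroxy-4,4-dimethylcyclohexa-2,5-dien-1-one), CNP0287270.0 | CCCC(=O)C1=C(O)C(C)(C)C(O)=C(Cc2c(O)c(CC3=C(O)C(C)(C)C(O)=C(C(=O)CCC)C3=O)c(O)c(C(=O)CCC)c2O)C1=O | target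

**Count and risks**
Total step count: 5. Longest linear sequence: 5 steps.

The three steps most likely to fail:

Step 4 (Proposed new method). The acidic trione, once formed, may protonate carbanion that has not yet reacted. The second acylation may also take place at oxygen or between the two arms, and both annulations must succeed on the same molecule. The fallback sets out from 6 and comes back to the route at 12; it makes the outer ring separately by known chemistry and joins it to the central ring by C-alkylation. Commercial phloroglucinol is acylated with cyclopropanecarbonyl chloride (AlCl3, PhNO2–CH2Cl2, Friedel–Crafts) to cyclopropyl(2,4,6-trihydroxyphenyl)methanone F1. Twofold C-methylation at one ring carbon (MeI, NaOMe, MeOH) should give 2-(cyclopropanecarbonyl)-3,5-dihydroxy-4,4-dimethylcyclohexa-2,5-dien-1-one F2. Two equivalents of the sodium enolate of F2 are then C-benzylated at the free ring carbon by dichloride 6 (NaOMe, MeOH–THF, 0 °C to rt) to give 12, which goes on to step 5.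

Step 5. The opening of the three cyclopropane rings may stop short, may cleave the distal C–C bond to leave isopropyl ketones, or may be followed by reduction of the carbonyl groups. The fallback sets out from 12 and comes back at 13. TMSCl and NaI (MeCN, 0 °C to rt) cleave the benzyl ethers and open each cyclopropyl ketone by attack of iodide at a ring CH2, which can only give the straight chain. The expected product is 6,6'-{[2,4,6-trihydroxy-5-(4-iodobutanoyl)-1,3-phenylene]bis(methylene)}bis[3,5-dihydroxy-2-(4-iodobutanoyl)-4,4-dimethylcyclohexa-2,5-dien-1-one] F3. Radical reduction of the three C–I bonds (Bu3SnH, AIBN, benzene, 80 °C) should then give 13.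

Step 2. Ionization of the electron-rich benzylic chloride during the reaction can lead to diarylmethane formation, and the acidic medium can remove benzyl groups. The fallback sets out from 4 and comes back at 6. Rieche formylation at both free positions (Cl2CHOMe, SnCl4, CH2Cl2, −20 °C, aqueous work-up) gives 2,4,6-tris(benzyloxy)-5-(cyclopropanecarbonyl)benzene-1,3-dicarbaldehyde F4. NaBH4 (THF–MeOH, −20 °C) should reduce only the aldehydes, giving [2,4,6-tris(benzyloxy)-3,5-bis(hydroxymethyl)phenyl](cyclopropyl)methanone F5. MsCl, Et3N and LiCl (THF, 0 °C) then convert F5 into dichloride 6 without acid.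

**Further compounds**
F1 | step 4 | cyclopropyl(2,4,6-trihydroxyphenyl)methanone | O=C(C1CC1)c1c(O)cc(O)cc1O
F2 | step 4 | 2-(cyclopropanecarbonyl)-3,5-dihydroxy-4,4-dimethylcyclohexa-2,5-dien-1-one | O=C(C1CC1)C1=C(O)C(C)(C)C(O)=CC1=O
F3 | step 5 | 6,6'-{[2,4,6-trihydroxy-5-(4-iodobutanoyl)-1,3-phenylene]bis(methylene)}bis[3,5-dihydroxy-2-(4-iodobutanoyl)-4,4-dimethylcyclohexa-2,5-dien-1-one] | ICCCC(=O)C1=C(O)C(C)(C)C(O)=C(Cc2c(O)c(CC3=C(O)C(C)(C)C(O)=C(C(=O)CCCI)C3=O)c(O)c(C(=O)CCCI)c2O)C1=O
F4 | step 2 | 2,4,6-tris(benzyloxy)-5-(cyclopropanecarbonyl)benzene-1,3-dicarbaldehyde | O=C(C1CC1)c1c(OCc2ccccc2)c(C=O)c(OCc2ccccc2)c(C=O)c1OCc1ccccc1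
F5 | step 2 | [2,4,6-tris(benzyloxy)-3,5-bis(hydroxymethyl)phenyl](cyclopropyl)methanone | O=C(C1CC1)c1c(OCc2ccccc2)c(CO)c(OCc2ccccc2)c(CO)c1OCc1ccccc1
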